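Ring A of the diaryl ether is cut at its C4–C5 bond (C1 = the carbon on the bridging oxygen). The feature exploited is the 1,3,5-trioxygenation of ring A (oxygens on C1, C3 and C5), which maps atom for atom onto triacetic acid lactone: a 5-aryloxyresorcinol is an isomer of a 4-aryloxy-6-methyl-2-pyrone. The crowded O–C1 bond to the 2,6-dioxygenated ring B is therefore made on the pyrone by addition–elimination, the lactone is opened, and one base-mediated Claisen cyclization closes and aromatizes ring A. Its precursor is the methyl (E)-3-aryloxy-5-oxohex-2-enoate carrying ring B as a bis(benzyl) mono(methoxymethyl) ether.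

Key step: step 6

Remark: the target is drawn as the free bis(hydrogen sulfate), so 15 and 16 are drawn in that form, although both would be handled as disodium salts until the final cold cation exchange; 3,5-bis(benzyloxy)phenol is taken as a catalogue compound.

Step 1
Reactants: 1 3,5-bis(benzyloxy)phenol
Product: 3 2,6-bis(benzyloxy)benzene-1,4-diol, via 2,6-bis(benzyloxy)-1,4-benzoquinone 2 (not isolated)
Conditions: ON(SO3K)2 (2.2 equiv), KH2PO4 buffer, acetone/H2O, rt; EtOAc extract shaken with aq. Na2S2O4, Ar
Reagents that add atoms: potassium nitrosodisulfonate (Fremy's salt), [K+].[K+].[O-]S(=O)(=O)N([O])S(=O)(=O)[O-]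
Why: In a Teuber oxidation two equivalents of the nitrosodisulfonate radical should convert the phenol, whose para position is free, into the para-quinone (new oxygen on the carbon between the two benzyloxy groups), and dithionite reduces this quinone to the hydroquinone in the work-up, the benzyl ethers being inert to both reagents.

Step 2
Reactants: 3 2,6-bis(benzyloxy)benzene-1,4-diol; 4 chloromethyl methyl ether
Product: 5 2,6-bis(benzyloxy)-4-(methoxymethoxy)phenol
Conditions: MOMCl (1.0 equiv), i-Pr2NEt (1.2 equiv), CH2Cl2, −20 to 0 °C, Ar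
Reagents that add atoms: chloromethyl methyl ether (4), COCCl
Why: This Williamson-type methoxymethylation should go to O4, the unhindered and more acidic hydroxyl, because O1 is flanked by two benzyloxy groups, and one equivalent of the chloride at low temperature limits double protection.

Step 3
Reactants: 6 4-hydroxy-6-methyl-2H-pyran-2-one
Product: 7 4-bromo-6-methyl-2H-pyran-2-one
Conditions: Bu4NBr, P2O5, toluene, 100 °C
Reagents that add atoms: tetrabutylammonium bromide, CCCC[N+](CCCC)(CCCC)CCCC.[Br-]
Why: This is the known deoxybromination of a vinylogous acid, in which P2O5 turns the C4 hydroxyl into a phosphate leaving group that bromide displaces by addition–elimination.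

Step 4
Reactants: 5 2,6-bis(benzyloxy)-4-(methoxymethoxy)phenol; 7 4-bromo-6-methyl-2H-pyran-2-one
Product: 8 4-[2,6-bis(benzyloxy)-4-(methoxymethoxy)phenoxy]-6-methyl-2H-pyran-2-one
Conditions: K2CO3, DMF, 60 °C
Reagents that add atoms: none
Why: Addition–elimination (nucleophilic vinylic substitution) at C4 of the pyrone, a vinylogous acyl bromide, lets the small phenoxide oxygen add conjugately despite its two ortho substituents, so the crowded aryl–oxygen bond is made without a metal catalyst.

Step 5
Reactants: 8 4-[2,6-bis(benzyloxy)-4-(methoxymethoxy)phenoxy]-6-methyl-2H-pyran-2-one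
Product: 9 methyl (2E)-3-[2,6-bis(benzyloxy)-4-(methoxymethoxy)phenoxy]-5-oxohex-2-enoate
Conditions: Mg(OMe)2 (2 equiv), MeOH, reflux; then AcOH, 0 °C
Reagents that add atoms: magnesium methoxide, C[O-].C[O-].[Mg+2]; methanol, CO
Why: Lactone methanolysis (ring-opening transesterification), known for 4-alkoxy-6-methyl-2-pyrones, should occur by magnesium-assisted attack of methoxide at the lactone carbonyl, release the C6 enolate as the methyl ketone, and keep the ring C3=C4 geometry so that ester and ketone arm stay cis, which is the (E)-enoate.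

Step 6
Reactants: 9 methyl (2E)-3-[2,6-bis(benzyloxy)-4-(methoxymethoxy)phenoxy]-5-oxohex-2-enoate
Product: 11 5-[2,6-bis(benzyloxy)-4-(methoxymethoxy)phenoxy]benzene-1,3-diol, via 5-(aryloxy)cyclohex-4-ene-1,3-dione 10 (not isolated)
Conditions: KOt-Bu (3 equiv), THF/t-BuOH, 0 to 50 °C, Ar; then AcOH
Reagents that add atoms: none
Why: The more acidic C4 methylene gives a dienolate that serves as a nucleophile-resistant reservoir, while reversible deprotonation of the ketone methyl (C6) gives the enolate whose carbon adds to the ester carbonyl, methoxide is expelled to give dione 10, and 10 enolizes irreversibly to the aromatic resorcinolate. The closest known reaction type is the intramolecular Claisen (Dieckmann-type) C-acylation of 3-alkoxy-5-oxohex-2-enoates to 5-alkoxyresorcinols, and more generally the Claisen cyclization of 3,5-diketo esters to phloroglucinols. Ring A closes in a 6-(enolendo)-exo-trig mode, forming its C4–C5 bond between the former methyl carbon and the former ester carbon. No stereocentre is created. The selectivity needed is C-acylation by the terminal enolate in preference to displacement of the aryloxide at the enol ether carbon or O-acylation back to the pyrone. It is secured by the (E)-enoate geometry, which holds the ester cis to the ketone arm, by the bulk of tert-butoxide, and by aromatization, which withdraws the product from every equilibrium.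

Step 7
Reactants: 11 5-[2,6-bis(benzyloxy)-4-(methoxymethoxy)phenoxy]benzene-1,3-diol; 12 benzyl bromide
Product: 13 3-(benzyloxy)-5-[2,6-bis(benzyloxy)-4-(methoxymethoxy)phenoxy]phenol
Conditions: BnBr (0.9 equiv), K2CO3, acetone, reflux
Reagents that add atoms: benzyl bromide (12), BrCc1ccccc1
Why: Williamson etherification of one of the two equivalent ring A hydroxyls with a deficit of bromide should keep the bis-ether low, the mono-ether being separated from recovered diol (recycled) and bis-ether while the methoxymethyl acetal is stable to carbonate.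

Step 8
Reactants: 13 3-(benzyloxy)-5-[2,6-bis(benzyloxy)-4-(methoxymethoxy)phenoxy]phenol
Product: 14 3,5-bis(benzyloxy)-4-[3-(benzyloxy)-5-hydroxyphenoxy]phenol
Conditions: ZnBr2, n-PrSH, CH2Cl2, 0 °C
Reagents that add atoms: none
Why: In this Lewis-acid-promoted acetal cleavage the thiol traps the methoxymethyl unit as a thioacetal, so no carbon electrophile is left to alkylate the electron-rich ring A (the reason an acetal and not a benzylic group was placed on O4), and the benzyl aryl ethers are inert to ZnBr2 at 0 °C.

Step 9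
Reactants: 14 3,5-bis(benzyloxy)-4-[3-(benzyloxy)-5-hydroxyphenoxy]phenol
Product: 15 3,5-bis(benzyloxy)-4-[3-(benzyloxy)-5-(sulfooxy)phenoxy]phenyl hydrogen sulfate
Conditions: SO3·pyridine (6 equiv), pyridine, 50 °C; then aq. NaHCO3
Reagents that add atoms: sulfur trioxide–pyridine complex, [O-]S(=O)(=O)[n+]1ccccc1
Why: O-Sulfation of phenols with the SO3·pyridine complex should convert the only two free hydroxyls (the ring A hydroxyl and ring B O4–H) into aryl sulfate monoesters and leave the benzyl ethers untouched.

Step 10
Reactants: 15 3,5-bis(benzyloxy)-4-[3-(benzyloxy)-5-(sulfooxy)phenoxy]phenyl hydrogen sulfate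
Product: 16 3-hydroxy-5-[2,6-dihydroxy-4-(sulfooxy)phenoxy]phenyl hydrogen sulfate (CNP0460023.0)
Conditions: H2 (1 atm), 10% Pd/C, MeOH/H2O, rt; then strong-acid cation-exchange resin (H+ form), 0 °C
Reagents that add atoms: none
Why: Catalytic hydrogenolysis should cleave the three benzyl aryl ethers, aryl sulfate monoester anions and the diaryl ether being stable to H2 over Pd/C, and cold cation exchange of the disodium salt gives the acid form drawn for the target.

Compound list
1 | 3,5-bis(benzyloxy)phenol | Oc1cc(OCc2ccccc2)cc(OCc2ccccc2)c1 | starting material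
2 | 2,6-bis(benzyloxy)cyclohexa-2,5-diene-1,4-dione | O=C1C=C(OCc2ccccc2)C(=O)C(OCc2ccccc2)=C1 | intermediate
3 | 2,6-bis(benzyloxy)benzene-1,4-diol | Oc1cc(OCc2ccccc2)c(O)c(OCc2ccccc2)c1 | intermediate
4 | chloromethyl methyl ether | COCCl | starting material
5 | 2,6-bis(benzyloxy)-4-(methoxymethoxy)phenol | COCOc1cc(OCc2ccccc2)c(O)c(OCc2ccccc2)c1 | intermediate
6 | 4-hydroxy-6-methyl-2H-pyran-2-one | Cc1cc(O)cc(=O)o1 | starting material
7 | 4-bromo-6-methyl-2H-pyran-2-one | Cc1cc(Br)cc(=O)o1 | intermediate
8 | 4-[2,6-bis(benzyloxy)-4-(methoxymethoxy)phenoxy]-6-methyl-2H-pyran-2-one | Cc1cc(Oc2c(OCc3ccccc3)cc(OCOC)cc2OCc2ccccc2)cc(=O)o1 | intermediate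
9 | methyl (2E)-3-[2,6-bis(benzyloxy)-4-(methoxymethoxy)phenoxy]-5-oxohex-2-enoate | COC(=O)/C=C(/Oc1c(OCc2ccccc2)cc(OCOC)cc1OCc1ccccc1)CC(C)=O | intermediate
10 | 5-[2,6-bis(benzyloxy)-4-(methoxymethoxy)phenoxy]cyclohex-4-ene-1,3-dione | O=C1CC(=O)C=C(Oc2c(OCc3ccccc3)cc(OCOC)cc2OCc2ccccc2)C1 | intermediate
11 | 5-[2,6-bis(benzyloxy)-4-(methoxymethoxy)phenoxy]benzene-1,3-diol | COCOc1cc(OCc2ccccc2)c(Oc2cc(O)cc(O)c2)c(OCc2ccccc2)c1 | intermediate
12 | benzyl bromide | BrCc1ccccc1 | starting material
13 | 3-(benzyloxy)-5-[2,6-bis(benzyloxy)-4-(methoxymethoxy)phenoxy]phenol | COCOc1cc(OCc2ccccc2)c(Oc2cc(O)cc(OCc3ccccc3)c2)c(OCc2ccccc2)c1 | intermediate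
14 | 3,5-bis(benzyloxy)-4-[3-(benzyloxy)-5-hydroxyphenoxy]phenol | Oc1cc(OCc2ccccc2)c(Oc2cc(O)cc(OCc3ccccc3)c2)c(OCc2ccccc2)c1 | intermediate
15 | 3,5-bis(benzyloxy)-4-[3-(benzyloxy)-5-(sulfooxy)phenoxy]phenyl hydrogen sulfate | O=S(=O)(O)Oc1cc(OCc2ccccc2)c(Oc2cc(OS(=O)(=O)O)cc(OCc3ccccc3)c2)c(OCc2ccccc2)c1 | intermediate
16 | 3-hydroxy-5-[2,6-dihydroxy-4-(sulfooxy)phenoxy]phenyl hydrogen sulfate | O=S(=O)(O)Oc1cc(O)cc(Oc2c(O)cc(OS(=O)(=O)O)cc2O)c1 | target

Total step count: 10. Longest linear sequence: 9 steps (steps 1, 2, 4, 5, 6, 7, 8, 9, 10 from compound 1).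

Steps most likely to fail

Step 6. The ring closure may lose to cleavage of the enol ether: methoxide set free during cyclization can displace the aryloxide at the enol ether carbon. Alternatively the substrate may stay parked as its C4 dienolate and relactonize to the pyrone. The fallback sets out from 5 and returns at 11. Commercial 5-bromobenzene-1,3-diol would be bis-allylated (allyl bromide, K2CO3, acetone) to 1-bromo-3,5-bis(prop-2-en-1-yloxy)benzene F1. An Ullmann ether synthesis of 5 with F1 (catalytic CuI, pyridine-2-carboxylic acid, K3PO4, DMSO, 90 °C) should then give 1,3-bis(benzyloxy)-2-[3,5-bis(prop-2-en-1-yloxy)phenoxy]-5-(methoxymethoxy)benzene F2. Deallylation with Pd(PPh3)4 (zerovalent palladium) and morpholine in THF would give diol 11.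

Step 5. Methoxide may add at C4 of the pyrone instead of at the lactone carbonyl, exchanging the aryloxy group for methoxy and so losing ring B. The fallback sets out from 5 and returns at 9. Oxa-Michael addition of 5 to methyl but-2-ynoate (K2CO3, DMF, 60 °C) should give methyl (2E)-3-[2,6-bis(benzyloxy)-4-(methoxymethoxy)phenoxy]but-2-enoate F3, in which the methyl group is cis to the ester. γ-Deprotonation with LDA (THF, −78 °C) and C-acylation of the lithium dienolate at the γ-carbon with N-methoxy-N-methylacetamide would give 9 after a mild acidic quench, with the required geometry retained.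

Step 2. Site selectivity between the two hydroxyls of the hydroquinone may be poor (alkylation at the hindered O1 or at both oxygens), and the hydroquinone may reoxidize in air. The fallback sets out from 3 and returns at 5. Peracetylation (Ac2O, pyridine) would give 2,6-bis(benzyloxy)-1,4-phenylene diacetate F4. Aminolysis with one equivalent of pyrrolidine (CH2Cl2, 0 °C) should remove only the unhindered acetate on O4 and give 2,6-bis(benzyloxy)-4-hydroxyphenyl acetate F5. Methoxymethylation of the single free hydroxyl (MOMCl, i-Pr2NEt, CH2Cl2) would give 2,6-bis(benzyloxy)-4-(methoxymethoxy)phenyl acetate F6. Methanolysis of the hindered acetate (K2CO3, MeOH) would then give 5.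

Further compounds
F1 | step 6 | 1-bromo-3,5-bis(prop-2-en-1-yloxy)benzene | C=CCOc1cc(Br)cc(OCC=C)c1
F2 | step 6 | 1,3-bis(benzyloxy)-2-[3,5-bis(prop-2-en-1-yloxy)phenoxy]-5-(methoxymethoxy)benzene | COCOc1cc(OCc2ccccc2)c(Oc2cc(OCC=C)cc(OCC=C)c2)c(OCc2ccccc2)c1
F3 | step 5 | methyl (2E)-3-[2,6-bis(benzyloxy)-4-(methoxymethoxy)phenoxy]but-2-enoate | COC(=O)/C=C(/Oc1c(OCc2ccccc2)cc(OCOC)cc1OCc1ccccc1)C
F4 | step 2 | 2,6-bis(benzyloxy)-1,4-phenylene diacetate | CC(=O)Oc1cc(OCc2ccccc2)c(OC(C)=O)c(OCc2ccccc2)c1
F5 | step 2 | 2,6-bis(benzyloxy)-4-hydroxyphenyl acetate | CC(=O)Oc1c(OCc2ccccc2)cc(O)cc1OCc1ccccc1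
F6 | step 2 | 2,6-bis(benzyloxy)-4-(methoxymethoxy)phenyl acetate | CC(=O)Oc1c(OCc2ccccc2)cc(OCOC)cc1OCc1ccccc1
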